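The plan rests on disconnecting C10–C10a of the phenanthrene. This leads back to ortho-terphenyl 15, in which ring A (C4b, C5–C8, C8a) carries an ethynyl group on C8a and ring D (C1–C4, C4a, C10a) already holds ring C on C4. The feature exploited lies in ring D. Of the two carbons flanking C4a, C4 is blocked by ring C, whereas C10a is a free CH para to the C3 oxygen, so the alkyne has only one carbon to attack. One PtCl2-catalysed cycloisomerisation forms the central ring and fixes the bay-aryl pattern of 16. Ring B is then coupled to C6, and the ethano bridge closes the twelve-membered ring.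

Key step: step 12

Assumption: the target SMILES carries no stereodescriptor, so the biaryl axes and the twisted bay region are left uncontrolled and the compound is made in racemic form.
Numbering: phenanthrene locants are those of the target (Cl on C2, O on C3, ring C on C4, ring B on C6, OMe on C7). In 12 the OH is para and the OMe meta to CHO, which places O on C6 and OMe on C7. In 1 the CH between OH and Br becomes C4.
Design choices:
- The directing carbamate is exchanged for the isopropyl ether at the trihalobenzene stage, where hot hydroxide meets neither ester nor aldehyde.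
- The ring B aldehyde travels as a dioxolane, so the ring C ester can be reduced alone.
- All three phenols are carried as isopropyl ethers, because BCl3 removes these beside the C7 methyl ether.
- No step uses catalytic hydrogenation, which would endanger the C–Cl bonds.

Step 1
Reactants: 1 5-bromo-2-chlorophenol
Product: 2 5-bromo-2-chlorophenyl N,N-diethylcarbamate
Conditions: Et2NCOCl, K2CO3, MeCN, reflux
Reagents that add atoms: N,N-diethylcarbamoyl chloride, CCN(CC)C(Cl)=O
Why: O-carbamoylation of a phenoxide (acyl substitution) is routine and installs the strongest oxygen-based director for the ortho-metalation that follows.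

Step 2
Reactants: 2 5-bromo-2-chlorophenyl N,N-diethylcarbamate
Product: 4 3-bromo-6-chloro-2-iodophenyl N,N-diethylcarbamate, via aryllithium 3 (not isolated)
Conditions: LiN(iPr)2 (LDA), THF, −78 °C; then I2, −78 °C → rt
Reagents that add atoms: iodine, [I][I]
Why: Directed ortho-metalation works here because the one CH next to the carbamate also lies next to bromine and is by far the most acidic, the amide base deprotonates without Br–Li exchange, and at −78 °C neither the anionic Fries shift nor loss of LiBr should compete before iodine traps 3.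

Step 3
Reactants: 4 3-bromo-6-chloro-2-iodophenyl N,N-diethylcarbamate
Product: 5 3-bromo-6-chloro-2-iodophenol
Conditions: NaOH, EtOH, reflux; then 1 M HCl
Reagents that add atoms: none
Why: Basic hydrolysis of the aryl carbamate (acyl substitution, then decarboxylation of the carbamic acid) is placed here because the substrate holds only aryl halides, so the forcing conditions have nothing else to attack.

Step 4
Reactants: 5 3-bromo-6-chloro-2-iodophenol
Product: 6 1-bromo-4-chloro-2-iodo-3-isopropoxybenzene
Conditions: iPrBr, K2CO3, DMF, 60 °C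
Reagents that add atoms: 2-bromopropane, CC(C)Br
Why: In this Williamson ether synthesis the acidic 2,6-dihalophenoxide is alkylated on oxygen by the secondary bromide in a dipolar aprotic solvent, and any E2 loss of the reagent is made up by excess.

Step 5
Reactants: 7 methyl 3-bromo-4-hydroxybenzoate
Product: 8 methyl 3-bromo-4-isopropoxybenzoate
Conditions: iPrBr, K2CO3, DMF, 60 °C
Reagents that add atoms: 2-bromopropane, CC(C)Br
Why: This is a Williamson ether synthesis on an acidic para-acyl phenol, and carbonate in DMF leaves the methyl ester alone.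

Step 6
Reactants: 8 methyl 3-bromo-4-isopropoxybenzoate
Product: 9 methyl 4-isopropoxy-3-(4,4,5,5-tetramethyl-1,3,2-dioxaborolan-2-yl)benzoate
Conditions: B2pin2, Pd(dppf)Cl2 (cat.), KOAc, dioxane, 90 °C
Reagents that add atoms: bis(pinacolato)diboron, CC1(C)OB(OC1(C)C)B1OC(C)(C)C(C)(C)O1
Why: In this Miyaura borylation of an aryl bromide, acetate is too weak a base to start Suzuki homocoupling or to touch the ester.

Step 7
Reactants: 6 1-bromo-4-chloro-2-iodo-3-isopropoxybenzene; 9 methyl 4-isopropoxy-3-(4,4,5,5-tetramethyl-1,3,2-dioxaborolan-2-yl)benzoate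
Product: 10 methyl 3-(6-bromo-3-chloro-2-isopropoxyphenyl)-4-isopropoxybenzoate
Conditions: Pd(PPh3)4 (cat.), K2CO3, DME/H2O, 80 °C, 9 not in excess
Reagents that add atoms: none
Why: This Suzuki–Miyaura coupling is site-selective because zerovalent palladium bearing PPh3 inserts much faster into C–I than into C–Br or C–Cl, and the bromide of 10, now ortho to an aryl group, is too hindered to couple again.

Step 8
Reactants: 10 methyl 3-(6-bromo-3-chloro-2-isopropoxyphenyl)-4-isopropoxybenzoate
Product: 11 methyl 3-[3-chloro-2-isopropoxy-6-(4,4,5,5-tetramethyl-1,3,2-dioxaborolan-2-yl)phenyl]-4-isopropoxybenzoate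
Conditions: B2pin2, Pd(dppf)Cl2 (cat.), KOAc, dioxane, 100 °C
Reagents that add atoms: bis(pinacolato)diboron, CC1(C)OB(OC1(C)C)B1OC(C)(C)C(C)(C)O1
Why: In this Miyaura borylation the catalyst inserts into the C–Br bond and leaves the electron-rich C–Cl bond next to the isopropoxy group untouched.

Step 9
Reactants: 12 2-bromo-4-hydroxy-5-methoxybenzaldehyde
Product: 13 2-bromo-5-methoxy-4-(methoxymethoxy)benzaldehyde
Conditions: MOMCl, K2CO3, DMF, 0 °C → rt
Reagents that add atoms: chloromethyl methyl ether, COCCl
Why: Williamson-type O-alkylation of the acidic vanillin-type phenol gives a MOM ether that withstands the basic coupling and homologation ahead and later falls to mild acid that spares isopropyl ethers.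

Step 10
Reactants: 11 methyl 3-[3-chloro-2-isopropoxy-6-(4,4,5,5-tetramethyl-1,3,2-dioxaborolan-2-yl)phenyl]-4-isopropoxybenzoate; 13 2-bromo-5-methoxy-4-(methoxymethoxy)benzaldehyde
Product: 14 methyl 3-[3-chloro-6-[2-formyl-4-methoxy-5-(methoxymethoxy)phenyl]-2-isopropoxyphenyl]-4-isopropoxybenzoate
Conditions: Pd(dppf)Cl2 (cat.), K3PO4, dioxane/H2O, 90 °C
Reagents that add atoms: none
Why: In this Suzuki–Miyaura coupling the ortho-formyl group speeds oxidative addition into the C–Br bond of 13, only two ortho substituents flank the new C4a–C4b bond, and the C–Cl bond is inert to this catalyst.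

Step 11
Reactants: 14 methyl 3-[3-chloro-6-[2-formyl-4-methoxy-5-(methoxymethoxy)phenyl]-2-isopropoxyphenyl]-4-isopropoxybenzoate
Product: 15 methyl 3-[3-chloro-6-[2-ethynyl-4-methoxy-5-(methoxymethoxy)phenyl]-2-isopropoxyphenyl]-4-isopropoxybenzoate
Conditions: dimethyl (1-diazo-2-oxopropyl)phosphonate, K2CO3, MeOH/THF, rt
Reagents that add atoms: dimethyl (1-diazo-2-oxopropyl)phosphonate, COP(=O)(OC)C(=[N+]=[N-])C(C)=O
Why: In the Ohira–Bestmann form of the Seyferth–Gilbert homologation, methanolysis frees the diazomethylphosphonate anion, which olefinates the non-enolisable aldehyde, and loss of N2 with a 1,2-hydrogen shift gives the terminal alkyne while K2CO3 in MeOH leaves the methyl ester and the MOM ether unchanged.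

Step 12
Reactants: 15 methyl 3-[3-chloro-6-[2-ethynyl-4-methoxy-5-(methoxymethoxy)phenyl]-2-isopropoxyphenyl]-4-isopropoxybenzoate
Product: 16 methyl 3-[2-chloro-3-isopropoxy-7-methoxy-6-(methoxymethoxy)phenanthren-4-yl]-4-isopropoxybenzoate
Conditions: PtCl2 (10 mol %), toluene, 80 °C, Ar
Reagents that add atoms: none
Why: PtCl2 binds the terminal alkyne of 15, either as the π complex or after a 1,2-hydrogen shift as the platinum vinylidene, and thereby makes the terminal carbon (the future C10) electrophilic; C10a of ring D attacks it in Friedel–Crafts fashion, and proton loss with protodemetalation restores the arene and releases divalent platinum. The closest known reaction type is the PtCl2-catalysed cycloisomerisation (intramolecular hydroarylation) of 2-ethynylbiaryls to phenanthrenes, which also builds helicenes, so the strain of a bay substituent lies within its reach. The single ring formed, the central ring C4a–C4b–C8a–C9–C10–C10a, closes in the 6-endo-dig mode, and no stereocentre is created. Site selectivity on ring D is secured by the substrate, since C4 is occupied by ring C and C10a is the only CH ortho to the C4a–C4b bond and is activated by the para isopropoxy group on C3. Preference for 6-endo over 5-exo closure, which would give a 9-methylenefluorene, is secured by the unsubstituted alkyne terminus, which is the open and, in the vinylidene, the metal-bound electrophilic carbon. The MOM ether lies para to the alkyne and cannot add to it, and should traces of HCl remove it the outcome is simply 17, the product of step 13.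

Step 13
Reactants: 16 methyl 3-[2-chloro-3-isopropoxy-7-methoxy-6-(methoxymethoxy)phenanthren-4-yl]-4-isopropoxybenzoate
Product: 17 methyl 3-(2-chloro-6-hydroxy-3-isopropoxy-7-methoxyphenanthren-4-yl)-4-isopropoxybenzoate
Conditions: conc. HCl (cat.), MeOH/THF, 50 °C
Reagents that add atoms: none
Why: Acid-catalysed acetal exchange with methanol (MOM cleavage) frees the C6 hydroxyl, while the aryl isopropyl ethers, the aryl chloride and the methyl ester (degenerate exchange in MeOH) persist.

Step 14
Reactants: 17 methyl 3-(2-chloro-6-hydroxy-3-isopropoxy-7-methoxyphenanthren-4-yl)-4-isopropoxybenzoate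
Product: 18 methyl 3-[2-chloro-3-isopropoxy-7-methoxy-6-(trifluoromethylsulfonyloxy)phenanthren-4-yl]-4-isopropoxybenzoate
Conditions: Tf2O, pyridine, CH2Cl2, 0 °C
Reagents that add atoms: trifluoromethanesulfonic anhydride, O=S(=O)(OS(=O)(=O)C(F)(F)F)C(F)(F)F
Why: O-sulfonylation of the only free phenol gives the aryl triflate, the one site in the molecule that a bisphosphine palladium catalyst will insert into.

Step 15
Reactants: 19 2-bromo-4-chlorophenol
Product: 20 2-bromo-4-chloro-1-isopropoxybenzene
Conditions: iPrBr, K2CO3, DMF, 60 °C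
Reagents that add atoms: 2-bromopropane, CC(C)Br
Why: This is a Williamson ether synthesis on a simple halophenol.

Step 16
Reactants: 20 2-bromo-4-chloro-1-isopropoxybenzene
Product: 22 2-bromo-6-chloro-3-isopropoxybenzaldehyde, via aryllithium 21 (not isolated)
Conditions: LiN(iPr)2 (LDA), THF, −78 °C; then DMF; then 1 M HCl
Reagents that add atoms: N,N-dimethylformamide, CN(C)C=O
Why: Deprotonative lithiation and formylation succeed because the CH flanked by bromine and chlorine is the most acidic position of 20 and gives the most stable anion (so no halogen migration is driven), the amide base does not exchange bromine, and the DMF adduct collapses to the aldehyde on acidic quench.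

Step 17
Reactants: 22 2-bromo-6-chloro-3-isopropoxybenzaldehyde
Product: 23 2-(2-bromo-6-chloro-3-isopropoxyphenyl)-1,3-dioxolane
Conditions: HOCH2CH2OH, p-TsOH (cat.), toluene, Dean–Stark, reflux
Reagents that add atoms: ethane-1,2-diol, OCCO
Why: Acid-catalysed acetalisation with azeotropic removal of water works well on this electron-poor aldehyde, and the acetal masks it against n-BuLi and LiAlH4.

Step 18
Reactants: 23 2-(2-bromo-6-chloro-3-isopropoxyphenyl)-1,3-dioxolane
Product: 25 2-[3-chloro-2-(1,3-dioxolan-2-yl)-6-isopropoxyphenyl]-4,4,5,5-tetramethyl-1,3,2-dioxaborolane, via aryllithium 24 (not isolated)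
Conditions: n-BuLi, THF, −78 °C; then iPrOBpin, −78 °C → rt; aq. NH4Cl
Reagents that add atoms: 2-isopropoxy-4,4,5,5-tetramethyl-1,3,2-dioxaborolane, CC(C)OB1OC(C)(C)C(C)(C)O1
Why: Bromine–lithium exchange, far faster than chlorine exchange at −78 °C, gives an aryllithium braced by two oxygen donors and meta to chlorine (no aryne pathway), and electrophilic borylation with the isopropoxy pinacol borate gives the boronate.

Step 19
Reactants: 18 methyl 3-[2-chloro-3-isopropoxy-7-methoxy-6-(trifluoromethylsulfonyloxy)phenanthren-4-yl]-4-isopropoxybenzoate; 25 2-[3-chloro-2-(1,3-dioxolan-2-yl)-6-isopropoxyphenyl]-4,4,5,5-tetramethyl-1,3,2-dioxaborolane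
Product: 26 methyl 3-[2-chloro-6-[3-chloro-2-(1,3-dioxolan-2-yl)-6-isopropoxyphenyl]-3-isopropoxy-7-methoxyphenanthren-4-yl]-4-isopropoxybenzoate
Conditions: Pd(dppf)Cl2 (cat.), K3PO4, dioxane/H2O, 95 °C, 25 in excess
Reagents that add atoms: none
Why: In this Suzuki–Miyaura coupling of an aryl triflate the bisphosphine palladium catalyst inserts into C–OTf but not into the two electron-rich aryl chlorides, and an excess of the hindered boronate offsets slow transmetalation in forming the triply ortho-substituted C6–ring B bond.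

Step 20
Reactants: 26 methyl 3-[2-chloro-6-[3-chloro-2-(1,3-dioxolan-2-yl)-6-isopropoxyphenyl]-3-isopropoxy-7-methoxyphenanthren-4-yl]-4-isopropoxybenzoate
Product: 27 [3-[2-chloro-6-[3-chloro-2-(1,3-dioxolan-2-yl)-6-isopropoxyphenyl]-3-isopropoxy-7-methoxyphenanthren-4-yl]-4-isopropoxyphenyl]methanol
Conditions: LiAlH4, THF, 0 °C; aq. work-up
Reagents that add atoms: none
Why: Hydride reduction takes the ester to the primary benzylic alcohol, and the dioxolane, the aryl ethers and the aryl chlorides are not attacked by LiAlH4 at 0 °C.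

Step 21
Reactants: 27 [3-[2-chloro-6-[3-chloro-2-(1,3-dioxolan-2-yl)-6-isopropoxyphenyl]-3-isopropoxy-7-methoxyphenanthren-4-yl]-4-isopropoxyphenyl]methanol
Product: 29 [3-[2-chloro-6-(3-chloro-2-formyl-6-isopropoxyphenyl)-3-isopropoxy-7-methoxyphenanthren-4-yl]-4-isopropoxybenzyl]triphenylphosphonium bromide, via dioxolane phosphonium bromide 28 (not isolated)
Conditions: PPh3·HBr, MeCN, reflux; then 2 M HCl, acetone, rt
Reagents that add atoms: triphenylphosphine hydrobromide, Br.c1ccc(cc1)P(c1ccccc1)c1ccccc1; water, O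
Why: The para-isopropoxybenzylic alcohol ionises readily in acid and is captured by PPh3 (SN1-type phosphonium salt formation), and the same acidic medium, completed with aqueous HCl, hydrolyses the dioxolane to the aldehyde.

Step 22
Reactants: 29 [3-[2-chloro-6-(3-chloro-2-formyl-6-isopropoxyphenyl)-3-isopropoxy-7-methoxyphenanthren-4-yl]-4-isopropoxybenzyl]triphenylphosphonium bromide
Product: 31 Z-configured macrocyclic stilbene (tri-O-isopropyl ether of the target bearing CH=CH in place of CH2CH2), via phosphonium ylide 30 (not isolated)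
Conditions: NaOMe, CH2Cl2, rt, slow syringe-pump addition of 29 (high dilution)
Reagents that add atoms: none
Why: In this intramolecular Wittig olefination under high dilution, methoxide forms the semi-stabilised benzylic ylide at low stationary concentration, rings B and C stand face to face on C6 and C4 so the reacting ends are close, and the ring can accept only the Z alkene, whose geometry is erased in the next step.

Step 23
Reactants: 31 Z-configured macrocyclic stilbene
Product: 32 tri-O-isopropyl ether of the target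
Conditions: TsNHNH2, NaOAc, DME/H2O, reflux
Reagents that add atoms: none
Why: Diimide reduction (concerted syn hydrogen transfer from HN=NH released by the tosylhydrazide) saturates the strained stilbene bond and, unlike catalytic hydrogenation, cannot cleave C–Cl bonds or touch the aromatic C9–C10 bond.

Step 24
Reactants: 32 tri-O-isopropyl ether of the target
Product: 33 target CNP0310669.0
Conditions: BCl3, CH2Cl2, −78 → 0 °C; then H2O
Reagents that add atoms: none
Why: In this Lewis acid dealkylation BCl3 cleaves the three secondary isopropyl aryl ethers by SN1-like loss of the isopropyl group at low temperature, where the primary methyl ether on C7, which has no neighbouring carbonyl group to chelate boron, should stay intact.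

Compound list
1 | 5-bromo-2-chlorophenol | Oc1cc(Br)ccc1Cl | starting material
2 | 5-bromo-2-chlorophenyl N,N-diethylcarbamate | CCN(CC)C(=O)Oc1cc(Br)ccc1Cl | intermediate
3 | [6-bromo-3-chloro-2-(diethylcarbamoyloxy)phenyl]lithium (formed in the flask) | CCN(CC)C(=O)Oc1c(Cl)ccc(Br)c1[Li] | intermediate
4 | 3-bromo-6-chloro-2-iodophenyl N,N-diethylcarbamate | CCN(CC)C(=O)Oc1c(Cl)ccc(Br)c1I | intermediate
5 | 3-bromo-6-chloro-2-iodophenol | Oc1c(Cl)ccc(Br)c1I | intermediate
6 | 1-bromo-4-chloro-2-iodo-3-isopropoxybenzene | CC(C)Oc1c(Cl)ccc(Br)c1I | intermediate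
7 | methyl 3-bromo-4-hydroxybenzoate | COC(=O)c1ccc(O)c(Br)c1 | starting material
8 | methyl 3-bromo-4-isopropoxybenzoate | COC(=O)c1ccc(OC(C)C)c(Br)c1 | intermediate
9 | methyl 4-isopropoxy-3-(4,4,5,5-tetramethyl-1,3,2-dioxaborolan-2-yl)benzoate | COC(=O)c1ccc(OC(C)C)c(c1)B1OC(C)(C)C(C)(C)O1 | intermediate
10 | methyl 3-(6-bromo-3-chloro-2-isopropoxyphenyl)-4-isopropoxybenzoate | COC(=O)c1ccc(OC(C)C)c(c1)-c1c(Br)ccc(Cl)c1OC(C)C | intermediate
11 | methyl 3-[3-chloro-2-isopropoxy-6-(4,4,5,5-tetramethyl-1,3,2-dioxaborolan-2-yl)phenyl]-4-isopropoxybenzoate | COC(=O)c1ccc(OC(C)C)c(c1)-c1c(ccc(Cl)c1OC(C)C)B1OC(C)(C)C(C)(C)O1 | intermediate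
12 | 2-bromo-4-hydroxy-5-methoxybenzaldehyde | COc1cc(C=O)c(Br)cc1O | starting material
13 | 2-bromo-5-methoxy-4-(methoxymethoxy)benzaldehyde | COCOc1cc(Br)c(C=O)cc1OC | intermediate
14 | methyl 3-[3-chloro-6-[2-formyl-4-methoxy-5-(methoxymethoxy)phenyl]-2-isopropoxyphenyl]-4-isopropoxybenzoate | COc1cc(C=O)c(cc1OCOC)-c1ccc(Cl)c(OC(C)C)c1-c1cc(ccc1OC(C)C)C(=O)OC | intermediate
15 | methyl 3-[3-chloro-6-[2-ethynyl-4-methoxy-5-(methoxymethoxy)phenyl]-2-isopropoxyphenyl]-4-isopropoxybenzoate | COc1cc(C#C)c(cc1OCOC)-c1ccc(Cl)c(OC(C)C)c1-c1cc(ccc1OC(C)C)C(=O)OC | intermediate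
16 | methyl 3-[2-chloro-3-isopropoxy-7-methoxy-6-(methoxymethoxy)phenanthren-4-yl]-4-isopropoxybenzoate | COc1cc2ccc3cc(Cl)c(OC(C)C)c(c3c2cc1OCOC)-c1cc(ccc1OC(C)C)C(=O)OC | intermediate
17 | methyl 3-(2-chloro-6-hydroxy-3-isopropoxy-7-methoxyphenanthren-4-yl)-4-isopropoxybenzoate | COc1cc2ccc3cc(Cl)c(OC(C)C)c(c3c2cc1O)-c1cc(ccc1OC(C)C)C(=O)OC | intermediate
18 | methyl 3-[2-chloro-3-isopropoxy-7-methoxy-6-(trifluoromethylsulfonyloxy)phenanthren-4-yl]-4-isopropoxybenzoate | COc1cc2ccc3cc(Cl)c(OC(C)C)c(c3c2cc1OS(=O)(=O)C(F)(F)F)-c1cc(ccc1OC(C)C)C(=O)OC | intermediate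
19 | 2-bromo-4-chlorophenol | Oc1ccc(Cl)cc1Br | starting material
20 | 2-bromo-4-chloro-1-isopropoxybenzene | CC(C)Oc1ccc(Cl)cc1Br | intermediate
21 | (2-bromo-6-chloro-3-isopropoxyphenyl)lithium (formed in the flask) | CC(C)Oc1ccc(Cl)c([Li])c1Br | intermediate
22 | 2-bromo-6-chloro-3-isopropoxybenzaldehyde | CC(C)Oc1ccc(Cl)c(C=O)c1Br | intermediate
23 | 2-(2-bromo-6-chloro-3-isopropoxyphenyl)-1,3-dioxolane | CC(C)Oc1ccc(Cl)c(C2OCCO2)c1Br | intermediate
24 | [3-chloro-2-(1,3-dioxolan-2-yl)-6-isopropoxyphenyl]lithium (formed in the flask) | CC(C)Oc1ccc(Cl)c(C2OCCO2)c1[Li] | intermediate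
25 | 2-[3-chloro-2-(1,3-dioxolan-2-yl)-6-isopropoxyphenyl]-4,4,5,5-tetramethyl-1,3,2-dioxaborolane | CC(C)Oc1ccc(Cl)c(C2OCCO2)c1B1OC(C)(C)C(C)(C)O1 | intermediate
26 | methyl 3-[2-chloro-6-[3-chloro-2-(1,3-dioxolan-2-yl)-6-isopropoxyphenyl]-3-isopropoxy-7-methoxyphenanthren-4-yl]-4-isopropoxybenzoate | COc1cc2ccc3cc(Cl)c(OC(C)C)c(c3c2cc1-c1c(OC(C)C)ccc(Cl)c1C1OCCO1)-c1cc(ccc1OC(C)C)C(=O)OC | intermediate
27 | [3-[2-chloro-6-[3-chloro-2-(1,3-dioxolan-2-yl)-6-isopropoxyphenyl]-3-isopropoxy-7-methoxyphenanthren-4-yl]-4-isopropoxyphenyl]methanol | COc1cc2ccc3cc(Cl)c(OC(C)C)c(c3c2cc1-c1c(OC(C)C)ccc(Cl)c1C1OCCO1)-c1cc(CO)ccc1OC(C)C | intermediate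
28 | [3-[2-chloro-6-[3-chloro-2-(1,3-dioxolan-2-yl)-6-isopropoxyphenyl]-3-isopropoxy-7-methoxyphenanthren-4-yl]-4-isopropoxybenzyl]triphenylphosphonium bromide (formed in the flask) | COc1cc2ccc3cc(Cl)c(OC(C)C)c(c3c2cc1-c1c(OC(C)C)ccc(Cl)c1C1OCCO1)-c1cc(C[P+](c2ccccc2)(c2ccccc2)c2ccccc2)ccc1OC(C)C.[Br-] | intermediate
29 | [3-[2-chloro-6-(3-chloro-2-formyl-6-isopropoxyphenyl)-3-isopropoxy-7-methoxyphenanthren-4-yl]-4-isopropoxybenzyl]triphenylphosphonium bromide | COc1cc2ccc3cc(Cl)c(OC(C)C)c(c3c2cc1-c1c(OC(C)C)ccc(Cl)c1C=O)-c1cc(C[P+](c2ccccc2)(c2ccccc2)c2ccccc2)ccc1OC(C)C.[Br-] | intermediate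
30 | benzylidene(triphenyl)phosphorane derived from 29 (formed in the flask) | COc1cc2ccc3cc(Cl)c(OC(C)C)c(c3c2cc1-c1c(OC(C)C)ccc(Cl)c1C=O)-c1cc(C=P(c2ccccc2)(c2ccccc2)c2ccccc2)ccc1OC(C)C | intermediate
31 | Z-configured macrocyclic stilbene, tri-O-isopropyl ether of the target bearing CH=CH between ring B and ring C | COc1cc2ccc3cc(Cl)c(OC(C)C)c4c3c2cc1-c1c(OC(C)C)ccc(Cl)c1/C=C\c1ccc(OC(C)C)c-4c1 | intermediate
32 | tri-O-isopropyl ether of the target (CH2CH2 bridge in place) | COc1cc2ccc3cc(Cl)c(OC(C)C)c4c3c2cc1-c1c(OC(C)C)ccc(Cl)c1CCc1ccc(OC(C)C)c-4c1 | intermediate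
33 | CNP0310669.0: 2-chloro-3-hydroxy-7-methoxyphenanthrene whose C4 carries ring C (2-hydroxyphenyl, linked on through its C5) and whose C6 carries ring B (3-chloro-6-hydroxyphenyl, linked on through its C2), the two rings joined by CH2CH2 | COc1cc2ccc3cc(Cl)c(O)c4c3c2cc1-c1c(O)ccc(Cl)c1CCc1ccc(O)c-4c1 | target

Total step count: 24. Longest linear sequence: 17 steps (steps 1–4, 7, 8, 10–14, 19–24).

Steps most likely to fail

Step 22 (macrocyclic Wittig reaction).
- What may go wrong: the ylide may add to the aldehyde of a second molecule faster than it closes the ring. The twelve-membered ring has to accept a planar cis double bond that fits the stacked rings B and C poorly, so oligomerisation would consume 29.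
- Fallback: install the saturated bridge first and close the ring at the C6–ring B biaryl bond instead.
- It sets out from triflate 18. iBu2AlH (CH2Cl2, −78 °C) reduces the ester to the benzylic alcohol F1 without touching the triflate, and PPh3·HBr (MeCN, reflux) gives the phosphonium bromide F2.
- An intermolecular Wittig reaction with bromo aldehyde 22 (K2CO3, 18-crown-6, CH2Cl2, reflux) gives the open stilbene F3 as an E/Z mixture. Diimide (TsNHNH2, NaOAc, DME/H2O, reflux) then gives the open bibenzyl F4.
- Under high dilution, B2pin2, Pd(dppf)Cl2 and KOAc in dioxane convert the less hindered C6 triflate into the bibenzyl boronate F5.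
- Addition of aqueous K3PO4 lets F5 couple with the ring B bromide in an intramolecular Suzuki–Miyaura reaction. Closure passes through a larger palladacycle and never needs an sp2 bridge. The sequence comes back to the route at 32.

Step 12 (key cycloisomerisation).
- What may go wrong: closure has to flatten rings A and D and press ring C against C5–H. Alkyne oligomerisation, hydration or 5-exo closure could therefore overtake the 6-endo path, or the catalyst could be held by the oxygen donors.
- Fallback: form the same C10–C10a bond by a Brønsted acid cyclisation.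
- It sets out from aldehyde 14. A Wittig reaction with (methoxymethyl)triphenylphosphonium chloride and KOtBu in THF gives the methyl enol ether F6 as an E/Z mixture.
- MeSO3H in CH2Cl2 at 0 °C protonates F6 to an oxocarbenium ion at the future C10. C10a attacks this ion, and loss of methanol aromatises the central ring.
- The acid also removes the MOM group, the methanol just released taking up its CH2 unit. The sequence therefore comes back to the route at phenol 17.

Step 19 (hindered Suzuki coupling at C6).
- What may go wrong: the boron of 25 sits between an alkoxy group and the dioxolanyl group. Protodeboronation may therefore outrun the slow transmetalation, while the triflate is slowly hydrolysed.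
- Fallback: reverse the polarity of the coupling.
- It sets out from 18. Miyaura borylation (B2pin2, Pd(dppf)Cl2, KOAc, dioxane, 90 °C) gives the phenanthren-6-ylboronate F7, which has a single ortho substituent and is far more robust.
- Coupling of F7 with bromide 23 (Pd(OAc)2, SPhos, K3PO4, toluene/H2O, 90 °C), in which C–Br reacts ahead of the hindered electron-rich chlorides, comes back to the route at 26.

Further compounds
F1 | step 22 | 2-chloro-4-[5-(hydroxymethyl)-2-isopropoxyphenyl]-3-isopropoxy-7-methoxyphenanthren-6-yl trifluoromethanesulfonate | COc1cc2ccc3cc(Cl)c(OC(C)C)c(c3c2cc1OS(=O)(=O)C(F)(F)F)-c1cc(CO)ccc1OC(C)C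
F2 | step 22 | [3-[2-chloro-3-isopropoxy-7-methoxy-6-(trifluoromethylsulfonyloxy)phenanthren-4-yl]-4-isopropoxybenzyl]triphenylphosphonium bromide | COc1cc2ccc3cc(Cl)c(OC(C)C)c(c3c2cc1OS(=O)(=O)C(F)(F)F)-c1cc(C[P+](c2ccccc2)(c2ccccc2)c2ccccc2)ccc1OC(C)C.[Br-]
F3 | step 22 | 4-[5-[2-(2-bromo-6-chloro-3-isopropoxyphenyl)ethenyl]-2-isopropoxyphenyl]-2-chloro-3-isopropoxy-7-methoxyphenanthren-6-yl trifluoromethanesulfonate (E/Z mixture) | COc1cc2ccc3cc(Cl)c(OC(C)C)c(c3c2cc1OS(=O)(=O)C(F)(F)F)-c1cc(C=Cc2c(Cl)ccc(OC(C)C)c2Br)ccc1OC(C)C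
F4 | step 22 | 4-[5-[2-(2-bromo-6-chloro-3-isopropoxyphenyl)ethyl]-2-isopropoxyphenyl]-2-chloro-3-isopropoxy-7-methoxyphenanthren-6-yl trifluoromethanesulfonate | COc1cc2ccc3cc(Cl)c(OC(C)C)c(c3c2cc1OS(=O)(=O)C(F)(F)F)-c1cc(CCc2c(Cl)ccc(OC(C)C)c2Br)ccc1OC(C)C
F5 | step 22 | 2-[4-[5-[2-(2-bromo-6-chloro-3-isopropoxyphenyl)ethyl]-2-isopropoxyphenyl]-2-chloro-3-isopropoxy-7-methoxyphenanthren-6-yl]-4,4,5,5-tetramethyl-1,3,2-dioxaborolane | COc1cc2ccc3cc(Cl)c(OC(C)C)c(c3c2cc1B1OC(C)(C)C(C)(C)O1)-c1cc(CCc2c(Cl)ccc(OC(C)C)c2Br)ccc1OC(C)C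
F6 | step 12 | methyl 3-[3-chloro-2-isopropoxy-6-[4-methoxy-5-(methoxymethoxy)-2-(2-methoxyethenyl)phenyl]phenyl]-4-isopropoxybenzoate (E/Z mixture) | COC=Cc1cc(OC)c(OCOC)cc1-c1ccc(Cl)c(OC(C)C)c1-c1cc(ccc1OC(C)C)C(=O)OC
F7 | step 19 | methyl 3-[2-chloro-3-isopropoxy-7-methoxy-6-(4,4,5,5-tetramethyl-1,3,2-dioxaborolan-2-yl)phenanthren-4-yl]-4-isopropoxybenzoate | COc1cc2ccc3cc(Cl)c(OC(C)C)c(c3c2cc1B1OC(C)(C)C(C)(C)O1)-c1cc(ccc1OC(C)C)C(=O)OC
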